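# Total synthesis of CNP0136963.1 by a Michael–Claisen construction of resorcinol ring B

## The problem

Target 27 is built on one benzene ring (ring C) with a single free CH. Ring C carries two trans-2,3-dihydrobenzofurans on opposite flanks and, at the carbon between their two benzylic attachment points, the CH2 group Cb of a seven-membered carbocycle. That carbocycle runs Cb–Ca–(two adjacent carbons of resorcinol ring B)–Cf and back through ring C, so Cf belongs both to the seven-membered ring and to one dihydrofuran (Ce, Cf); the other dihydrofuran (Cc, Cd) is remote from it.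

There are five stereocentres: Ca (S), Cc (R), Cd (R), Ce (S) and Cf (S). Within each dihydrofuran the trans relation is the stable one, so one centre of each pair can be corrected by equilibration. The two pairs lie on opposite sides of a flat arene and cannot control each other, and Ca is insulated from both by Cb, so three independent sources of absolute configuration are needed.

The O–CH(aryl) bonds are 4-oxygenated benzylic ethers that ionise in acid, every ring is electron-rich and open to oxidants and electrophiles, and six phenols have to be masked to the end.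

Ring C poses a regiochemical problem of its own. The carbon that must receive Cc lies between two oxygens and next to the carbon that takes Cb, whereas the carbon that stays CH is the more accessible nucleophilic site.

The feature that opens the route is ring B. Its two adjacent oxygen-free carbons are bonded to Ca and Cf and its two C–O carbons are 1,3-related, which is the pattern of a 4,5-disubstituted cyclohexane-1,3-dione. A 2-oxopropyl arm on Ca and an acrylate on Cf can therefore deliver ring B and the seven-membered ring in one operation.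

## Retrosynthesis

**27 from 26.** The six phenols are uncovered last by cleaving nine O–CH3 bonds of nonamethyl ether 26. Methyl ethers are chosen over benzyl or silyl groups because they survive every reagent of the route, and because three of them arrive already in place with the building blocks 2, 9 and 18. The forward step must leave two benzylic aryl ethers intact.

**26 from 24.** Ring B is taken back to cyclohexane-1,3-dione 24 by adding one molecule of H2 and removing the two O-methyl groups. This trades an arene for two carbonyl groups that can be made by enolate chemistry, and it turns the two ring-fusion carbons of ring B into sp3 centres whose configuration is irrelevant. The forward dehydrogenation must not touch the other electron-rich rings.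

**24 from 22.** Two bonds of the dione are cut: the ring-fusion bond between the carbon on Ca and the carbon on Cf, and the bond between one carbonyl carbon and the CH2 flanked by both carbonyls. This gives keto acrylate 22, in which Ca carries a 2-oxopropyl arm and Cf a methyl acrylate. Against a Friedel–Crafts or cross-coupling closure of the seven-membered ring onto a ready-made ring B, this cut needs no functionalised resorcinol and forms ring B and the carbocycle together. The precursor is simpler by two rings. The forward reaction must choose the methylene enolate for the Michael step and the methyl enolate for the Claisen step, and must not disturb Cf.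

**22 from 19.** The acrylate C=C is cut by a Wittig disconnection to aldehyde 21, which comes from the methyl ester at Cf in 19 by way of diol 20. Reducing ester and ketone together and oxidising both back avoids a ketone protecting group. The forward sequence must handle an epimerisable α-aryl aldehyde briefly and olefinate it in the presence of a methyl ketone.

**19 from 17 and 18, and 17 from 15.** The Ca–aryl bond is cut to enone 17 and 4-methoxyphenylboronic acid 18, so that Ca is set by a chiral rhodium catalyst on an acyclic enone, away from the influence of the distant stereocentres. Enone 17 is traced through a cross-metathesis to allyl arene 16 and through a Stille disconnection of the ring C–Cb bond to aryl triflate 15. The triflate oxygen is the 5-OH of naringenin, so the position of Cb is fixed by the starting material. Forward, a hindered triflate must couple and the benzylic enone must not slip into conjugation with ring C before the aryl group adds.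

**15 from 10, and 10 from 8 and 9.** The remote dihydrofuran is opened at the Cc–Cd bond: Cc becomes a diaryl carbene carbon and Cd the CH2 of a 4-methoxybenzyl ether, the known asymmetric C–H insertion route to 2,3-diaryl-2,3-dihydrobenzofurans (12 to 14 via 13). The insertion gives the cis ring 14, which acid turns into trans 15. This is preferred to a quinone methide annulation because a chiral dirhodium catalyst can impose the absolute configuration that ring C cannot relay. The carbene precursor is hydrazone 12 of diaryl ketone 10, and the ketone is cut at both C–C(=O) bonds to aryl iodide 8, carbon monoxide and 3,5-dimethoxyphenylboronic acid 9. Forward, a di-ortho-substituted iodide must be carbonylated in the presence of a triflate, and a hindered ketone must be condensed without harming the ester.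

**8 from 6, and 6 from 1 and 2.** The bond between ring C and Cf is cut by reversing an oxidative aryl shift: dihydrobenzofuran ester 8 comes from flavanone 6 by ring contraction, through enol ether 7. This brings Ce from the chiral pool and places an ester, the acrylate precursor, on Cf. Flavanone 6 is the 5-triflate of iodide 5. The iodine is introduced ortho to the free, chelated 5-OH of ether 4, which solves the regiochemical problem of ring C before the directing phenol is spent as the triflate. Ether 4 comes from (2S)-naringenin 1 by two Mitsunobu etherifications, the first with 4-methoxybenzyl alcohol 2 (giving 3), whose benzylic carbon and aryl group later become Cd and its substituent. The forward steps must keep the base-labile C2 centre of the flavanone intact.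

## Roads not taken

**Alternative 1:** The cut is the bond between ring C and Cc. The forward key step is the same trivalent-iodine ring contraction that serves step 5, but applied to flavanone triflate A2 so that the flavanone becomes the remote dihydrofuran A1, with a methyl ester on Cc.

- Merits: one step gives a trans dihydrofuran with the triflate at the carbon that takes Cb and a benzyloxy group at the oxygen of the second furan, so ring C needs no substitution chemistry for this half.
- Weak points: Cd has the R configuration, so A1 maps onto the unnatural (2R)-naringenin A3, whereas natural material gives the antipode. The ester on Cc must become a 3,5-dihydroxyphenyl ring, by decarboxylative arylation at an epimerisable centre or by a second de novo arene synthesis. The Ce/Cf dihydrofuran, which carries the connections to ring B, would still have to be built with catalyst control at the harder position of ring C.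
- Comparison: Alternative 1 reaches the remote ring in one step where the chosen plan spends steps 6 to 9 and a chiral dirhodium catalyst. Against that, the chosen plan uses the ring contraction where the natural configuration fits and where the ester is exactly the handle the key step needs.

**Alternative 2:** The cut goes through ring C itself. Diazo ketone A5 is irradiated and a cascade of Wolff rearrangement, [2+2] addition to the tethered alkynyl ether, four-electron ring opening and six-electron ring closure gives phenol A4, with ring C and the remote dihydrofuran formed together.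

- Merits: the substitution pattern of ring C is fixed by construction, so the regiochemical problem that the chosen plan solves with a directed iodination does not arise for this half. The CH2O group for Cb is in place and the route is convergent.
- Weak points: A5 must carry Cc and Cd, set beforehand in an open chain, next to a diazo ketone at a branched carbon and an acid-sensitive ethynyl ether. After A4 the Ce/Cf dihydrofuran still has to be built on a phenol with two open ortho positions and with its own source of chirality, and the seven-membered ring and ring B remain. The step count is clearly higher.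
- Comparison: Alternative 2 is better in the regiocontrol of ring C. The chosen plan sets against it the chiral pool for Ce and Cf and a shorter path to the key step.

**Alternative 3:** The cut is the Ca–Cb bond. Eight-membered sulfone A7 undergoes a Ramberg–Bäcklund reaction (halogenation next to sulfur, closure across the ring, loss of SO2) to dibenzosuberene A6, whose Ca=Cb double bond must then be hydrogenated.

- Merits: ring B enters as a finished arene, so no dehydrogenation is needed in the presence of electron-rich rings and no base-labile acrylate is carried. The medium ring is closed by easy C–S bond formation and the extrusion tolerates aryl ethers. In the mildness of its endgame this road is better than the chosen one.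
- Weak points: A7 presupposes the Cf–ring B bond, so both dihydrofurans must be 2,3-diaryl rings made with catalyst control and ring B must be brought in with a benzylic handle. Ca is left to the hydrogenation of a trisubstituted, stilbene-like alkene in a seven-membered ring, where facial control by Cf is uncertain and the benzylic C–O bonds are at risk.
- Comparison: the chosen plan fixes Ca by a catalyst on an acyclic enone before the ring exists and builds ring B from small fragments. Its price is the base-mediated key step and the late aromatisation.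

Key step: step 15

Assumption: (2S)-naringenin of high enantiomeric purity is used, and the enantiomer of each chiral rhodium catalyst is assigned by analogy with simple substrates, the antipodal ligand being taken if the sense proves opposite.

## Route

Step 1
Reactants: 1 (2S)-naringenin; 2 4-methoxybenzyl alcohol
Product: 3 (2S)-5-hydroxy-2-(4-hydroxyphenyl)-7-[(4-methoxybenzyl)oxy]chroman-4-one
Conditions: PPh3, DIAD, THF, 0 °C → rt
Reagents that add atoms: none
Why: Mitsunobu etherification; the 7-OH, para to the carbonyl group, is the most acidic phenol and should react first, and the neutral conditions avoid the base-induced chalcone opening that would racemise C2; the benzylic CH2 introduced here is the future Cd.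

Step 2
Reactants: 3 (2S)-5-hydroxy-2-(4-hydroxyphenyl)-7-[(4-methoxybenzyl)oxy]chroman-4-one
Product: 4 (2S)-5-hydroxy-7-[(4-methoxybenzyl)oxy]-2-(4-methoxyphenyl)chroman-4-one
Conditions: MeOH, PPh3, DIAD, THF, 0 °C → rt
Reagents that add atoms: methanol, CO
Why: Second Mitsunobu etherification; the 4′-OH reacts, while the 5-OH is hydrogen-bonded to the C4 carbonyl and flanked by it, so it should stay free for the next step.

Step 3
Reactants: 4 (2S)-5-hydroxy-7-[(4-methoxybenzyl)oxy]-2-(4-methoxyphenyl)chroman-4-one
Product: 5 (2S)-5-hydroxy-6-iodo-7-[(4-methoxybenzyl)oxy]-2-(4-methoxyphenyl)chroman-4-one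
Conditions: BnMe3N+ ICl2−, CaCO3, CH2Cl2–MeOH, rt
Reagents that add atoms: benzyltrimethylammonium dichloroiodate, C[N+](C)(C)Cc1ccccc1.Cl[I-]Cl
Why: Electrophilic aromatic iodination directed to the only open position ortho to the free chelated 5-OH, as known for 5-hydroxy-7-alkoxyflavonoids with this reagent; it marks the ring C carbon between the two oxygens, which must carry Cc, and the buffered medium leaves C2 alone.

Step 4
Reactants: 5 (2S)-5-hydroxy-6-iodo-7-[(4-methoxybenzyl)oxy]-2-(4-methoxyphenyl)chroman-4-one
Product: 6 (2S)-6-iodo-7-[(4-methoxybenzyl)oxy]-2-(4-methoxyphenyl)-4-oxochroman-5-yl trifluoromethanesulfonate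
Conditions: Tf2O, pyridine, CH2Cl2, 0 °C
Reagents that add atoms: trifluoromethanesulfonic anhydride, O=S(=O)(OS(=O)(=O)C(F)(F)F)C(F)(F)F
Why: O-Sulfonylation of the chelated phenol; it masks the last phenol before the oxidation and installs the leaving group for the later C–C coupling at the carbon that takes Cb.

Step 5
Reactants: 6 (2S)-6-iodo-7-[(4-methoxybenzyl)oxy]-2-(4-methoxyphenyl)-4-oxochroman-5-yl trifluoromethanesulfonate
Product: 8 methyl (2S,3S)-5-iodo-6-[(4-methoxybenzyl)oxy]-2-(4-methoxyphenyl)-4-(triflyloxy)-2,3-dihydrobenzofuran-3-carboxylate (trans ester), via methyl enol ether 7 (not isolated)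
Conditions: PhI(OAc)2, H2SO4 (cat.), HC(OMe)3, 0 °C → rt
Reagents that add atoms: trimethyl orthoformate, COC(OC)OC; water, O
Why: Oxidative ring contraction of a flavanone by trivalent iodine: acid and orthoformate give enol ether 7, the iodane bonds to C3 anti to the C2 aryl group, and the ring A carbon shifts from C4 to C3 as PhI leaves, the resulting dimethoxycarbenium ion ending as the methyl ester; C2 is not involved and stays S (Ce), and Cf is set trans to it by the anti shift and is in any case the stable epimer.

Step 6
Reactants: 8 methyl (2S,3S)-5-iodo-6-[(4-methoxybenzyl)oxy]-2-(4-methoxyphenyl)-4-(triflyloxy)-2,3-dihydrobenzofuran-3-carboxylate; 9 3,5-dimethoxyphenylboronic acid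
Product: 10 methyl (2S,3S)-5-(3,5-dimethoxybenzoyl)-6-[(4-methoxybenzyl)oxy]-2-(4-methoxyphenyl)-4-(triflyloxy)-2,3-dihydrobenzofuran-3-carboxylate
Conditions: CO (1 atm), PdCl2(IPr)(3-chloropyridine) [IPr = 1,3-bis(2,6-diisopropylphenyl)imidazol-2-ylidene] (3 mol %), Cs2CO3, PhCl, 80 °C
Reagents that add atoms: carbon monoxide, [C-]#[O+]
Why: Carbonylative Suzuki–Miyaura coupling with the carbene-ligated palladium catalyst documented for di-ortho-substituted aryl iodides; CO insertion should outrun direct biaryl coupling at the hindered carbon, and the C–I bond reacts well ahead of the C–OTf bond.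

Step 7
Reactants: 10 methyl (2S,3S)-5-(3,5-dimethoxybenzoyl)-6-[(4-methoxybenzyl)oxy]-2-(4-methoxyphenyl)-4-(triflyloxy)-2,3-dihydrobenzofuran-3-carboxylate
Product: 12 hydrazone of ketone 10 (C=N–NH2 at the diaryl ketone carbon), via N-silyl hydrazone 11 (not isolated)
Conditions: (t-BuMe2SiNH)2, Sc(OTf)3 (1 mol %), PhCl, 80 °C; then Bu4NF, AcOH, THF, 0 °C
Reagents that add atoms: 1,2-bis(tert-butyldimethylsilyl)hydrazine, CC(C)(C)[Si](C)(C)NN[Si](C)(C)C(C)(C)C
Why: Scandium-catalysed condensation with the bis-silylhydrazine (Myers hydrazone synthesis) reaches hindered ketones without free hydrazine, so the methyl ester and the aryl triflate should not be attacked; buffered fluoride then frees the N–H hydrazone, which is used at once.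

Step 8
Reactants: 12 hydrazone of ketone 10
Product: 14 methyl (2S,3S,5R,6S)-5-(3,5-dimethoxyphenyl)-2,6-bis(4-methoxyphenyl)-4-(triflyloxy)-2,3,5,6-tetrahydrobenzo[1,2-b:5,4-b']difuran-3-carboxylate (new ring cis), via diaryldiazomethane 13 (not isolated)
Conditions: MnO2, MeCN, 0 °C; then Rh2(R-PTAD)4 [PTAD = (1-adamantyl)(phthalimido)acetate] (1 mol %), 0 °C → rt
Reagents that add atoms: none
Why: Oxidation to the diaryldiazomethane and dirhodium-catalysed intramolecular 1,5 C–H insertion of the donor/donor carbene into the O–CH2 bond of the 4-methoxybenzyl ether, the reaction established for 2,3-diaryl-2,3-dihydrobenzofurans from 2-benzyloxybenzophenone hydrazones; the chiral carboxylate ligands set Cc (R) and the concerted insertion gives the cis ring (Cd S).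

Step 9
Reactants: 14 methyl (2S,3S,5R,6S)-5-(3,5-dimethoxyphenyl)-2,6-bis(4-methoxyphenyl)-4-(triflyloxy)-2,3,5,6-tetrahydrobenzo[1,2-b:5,4-b']difuran-3-carboxylate
Product: 15 methyl (2S,3S,5R,6R)-5-(3,5-dimethoxyphenyl)-2,6-bis(4-methoxyphenyl)-4-(triflyloxy)-2,3,5,6-tetrahydrobenzo[1,2-b:5,4-b']difuran-3-carboxylate (both rings trans)
Conditions: CF3CO2H, CH2Cl2, 0 °C → rt
Reagents that add atoms: none
Why: Acid epimerisation: reversible heterolysis of the Cd–O bond gives a 4-methoxybenzyl cation that recloses on the phenol to the more stable trans ring (Cd R) while Cc, Ce and Cf take no part; the ester-bearing ring is already trans and ionises more slowly because the ester destabilises a cation at Ce.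

Step 10
Reactants: 15 methyl (2S,3S,5R,6R)-5-(3,5-dimethoxyphenyl)-2,6-bis(4-methoxyphenyl)-4-(triflyloxy)-2,3,5,6-tetrahydrobenzo[1,2-b:5,4-b']difuran-3-carboxylate
Product: 16 methyl (2S,3S,5R,6R)-4-allyl-5-(3,5-dimethoxyphenyl)-2,6-bis(4-methoxyphenyl)-2,3,5,6-tetrahydrobenzo[1,2-b:5,4-b']difuran-3-carboxylate
Conditions: allylSnBu3, Pd(PPh3)4 (10 mol %), LiCl, dioxane, 100 °C
Reagents that add atoms: allyltributylstannane, C=CC[Sn](CCCC)(CCCC)CCCC
Why: Stille coupling of an aryl triflate with chloride assistance; the allyl group is small enough for the doubly flanked position, and its first carbon becomes Cb.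

Step 11
Reactants: 16 methyl (2S,3S,5R,6R)-4-allyl-5-(3,5-dimethoxyphenyl)-2,6-bis(4-methoxyphenyl)-2,3,5,6-tetrahydrobenzo[1,2-b:5,4-b']difuran-3-carboxylate
Product: 17 methyl (2S,3S,5R,6R)-5-(3,5-dimethoxyphenyl)-2,6-bis(4-methoxyphenyl)-4-[(2E)-4-oxopent-2-en-1-yl]-2,3,5,6-tetrahydrobenzo[1,2-b:5,4-b']difuran-3-carboxylate
Conditions: methyl vinyl ketone, second-generation Hoveyda–Grubbs catalyst (5 mol %), CH2Cl2, 40 °C
Reagents that add atoms: methyl vinyl ketone, C=CC(C)=O
Why: Olefin cross-metathesis of a terminal allyl arene with an electron-poor enone partner, which should give the E-enone selectively because the enone partner does not readily homodimerise.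

Step 12
Reactants: 17 methyl (2S,3S,5R,6R)-5-(3,5-dimethoxyphenyl)-2,6-bis(4-methoxyphenyl)-4-[(2E)-4-oxopent-2-en-1-yl]-2,3,5,6-tetrahydrobenzo[1,2-b:5,4-b']difuran-3-carboxylate; 18 4-methoxyphenylboronic acid
Product: 19 methyl (2S,3S,5R,6R)-5-(3,5-dimethoxyphenyl)-2,6-bis(4-methoxyphenyl)-4-[(2R)-2-(4-methoxyphenyl)-4-oxopentyl]-2,3,5,6-tetrahydrobenzo[1,2-b:5,4-b']difuran-3-carboxylate
Conditions: [Rh(OH)((S)-BINAP)]2 (3 mol % Rh), dioxane–H2O (10:1), 35 °C
Reagents that add atoms: none
Why: Hayashi–Miyaura asymmetric conjugate addition of an arylboronic acid to an acyclic E-enone; the BINAP-bound aryl–rhodium species selects the enone face and sets Ca under catalyst control, the older centres being too far away to interfere, and the hydroxo complex works without added base so the benzylic enone should not isomerise into conjugation with ring C.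

Step 13
Reactants: 19 methyl (2S,3S,5R,6R)-5-(3,5-dimethoxyphenyl)-2,6-bis(4-methoxyphenyl)-4-[(2R)-2-(4-methoxyphenyl)-4-oxopentyl]-2,3,5,6-tetrahydrobenzo[1,2-b:5,4-b']difuran-3-carboxylate
Product: 20 (4R)-5-[(2S,3R,5R,6R)-5-(3,5-dimethoxyphenyl)-3-(hydroxymethyl)-2,6-bis(4-methoxyphenyl)-2,3,5,6-tetrahydrobenzo[1,2-b:5,4-b']difuran-4-yl]-4-(4-methoxyphenyl)pentan-2-ol (epimers at the carbinol carbon)
Conditions: LiAlH4, THF, 0 °C
Reagents that add atoms: none
Why: Hydride reduction of ester and ketone together, which frees the Cf carbon as a primary alcohol without a ketone protecting group; the new carbinol centre is oxidised away in the next step and needs no control.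

Step 14
Reactants: 20 (4R)-5-[(2S,3R,5R,6R)-5-(3,5-dimethoxyphenyl)-3-(hydroxymethyl)-2,6-bis(4-methoxyphenyl)-2,3,5,6-tetrahydrobenzo[1,2-b:5,4-b']difuran-4-yl]-4-(4-methoxyphenyl)pentan-2-ol
Product: 22 methyl (2E)-3-{(2S,3S,5R,6R)-5-(3,5-dimethoxyphenyl)-2,6-bis(4-methoxyphenyl)-4-[(2R)-2-(4-methoxyphenyl)-4-oxopentyl]-2,3,5,6-tetrahydrobenzo[1,2-b:5,4-b']difuran-3-yl}prop-2-enoate (keto acrylate), via keto aldehyde 21 (not isolated)
Conditions: Dess–Martin periodinane, NaHCO3, CH2Cl2, 0 °C → rt; then Ph3P=CHCO2Me, rt
Reagents that add atoms: methyl (triphenylphosphoranylidene)acetate, COC(=O)C=P(c1ccccc1)(c1ccccc1)c1ccccc1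
Why: Dess–Martin oxidation of both alcohols followed in the same flask by Wittig olefination; the stabilised ylide reacts only with the aldehyde and gives the E-acrylate, and taking the α-aryl aldehyde on at once limits epimerisation at Cf.

Step 15
Reactants: 22 methyl (2E)-3-{(2S,3S,5R,6R)-5-(3,5-dimethoxyphenyl)-2,6-bis(4-methoxyphenyl)-4-[(2R)-2-(4-methoxyphenyl)-4-oxopentyl]-2,3,5,6-tetrahydrobenzo[1,2-b:5,4-b']difuran-3-yl}prop-2-enoate
Product: 24 cyclohexane-1,3-dione fused on the new seven-membered ring (heptamethyl ether; Ca R and Cf S by the sequence rule with unchanged geometry; Cc R; Cd R; Ce S; two ring-fusion centres unassigned), via Michael adduct 23 (not isolated)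
Conditions: NaOMe (3 equiv), MeOH–THF (0.01 M), 0 → 60 °C; then AcOH
Reagents that add atoms: none
Why: Methoxide equilibrates the two ketone enolates; the more substituted methylene enolate adds to the acrylate β-carbon and closes the seven-membered ring (7-exo-trig) to give 23, after which the methyl enolate attacks the ester carbonyl and closes the six-membered ring (6-exo-trig, Claisen condensation) with loss of methoxide. The closest known reaction is the Michael–Claisen [3+3] annulation of ketones with α,β-unsaturated esters to cyclohexane-1,3-diones under thermodynamic enolate control, here with the Michael step made intramolecular. The sequence is pulled forward by the last step, since the dione is deprotonated to a stabilised enolate that no earlier equilibrium can reverse. The two sp3 centres created at the ring fusion become arene carbons in step 16, so their configuration is not controlled and does not matter. The selectivity needed is between the two enolates and is secured by ring size: the methyl enolate could reach the acrylate only through a nine-membered ring, and only the methyl enolate can then reach the ester through a six-membered one. The second requirement is that Cf keeps its configuration although its hydrogen is γ to the ester: proton exchange there is reversible, returns the trans ring as the stable epimer, and cannot open the dihydrofuran because that would be a reverse 5-endo-trig process with the C–O bond orthogonal to the dienolate. High dilution and the matching of alkoxide to ester keep intermolecular addition and transesterification out of the picture.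

Step 16
Reactants: 24 cyclohexane-1,3-dione fused on the seven-membered ring
Product: 26 nonamethyl ether of the target (Ca S; Cc R; Cd R; Ce S; Cf S), via ring B monomethyl ether 25 (not isolated)
Conditions: I2, MeOH, 65 °C; evaporate; then MeI, K2CO3, acetone, 56 °C
Reagents that add atoms: methanol, CO; iodomethane, CI
Why: Iodine-mediated dehydrogenative aromatisation of a cyclohexane-1,3-dione in methanol (enol ether formation, α-iodination, loss of HI), a known route to resorcinol methyl ethers; the two transient ring-fusion centres disappear, and the Williamson methylation collects partly methylated material into one compound.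

Step 17
Reactants: 26 nonamethyl ether of the target
Product: 27 CNP0136963.1 (Ca S; Cc R; Cd R; Ce S; Cf S)
Conditions: BBr3, CH2Cl2, −78 °C → rt; then MeOH, H2O
Reagents that add atoms: none
Why: Lewis-acid cleavage of all nine aryl methyl ethers, the usual last step for permethylated dihydrobenzofuran oligostilbenes; both dihydrofurans are the trans, thermodynamic isomers, so any transient ionisation of a benzylic C–O bond should return the same ring.

## Compound list

1 | (2S)-naringenin | O=C1C[C@@H](c2ccc(O)cc2)Oc2cc(O)cc(O)c21 | starting material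
2 | 4-methoxybenzyl alcohol | COc1ccc(CO)cc1 | starting material
3 | (2S)-5-hydroxy-2-(4-hydroxyphenyl)-7-[(4-methoxybenzyl)oxy]chroman-4-one | O=C1C[C@@H](c2ccc(O)cc2)Oc2cc(OCc3ccc(OC)cc3)cc(O)c21 | intermediate
4 | (2S)-5-hydroxy-7-[(4-methoxybenzyl)oxy]-2-(4-methoxyphenyl)chroman-4-one | O=C1C[C@@H](c2ccc(OC)cc2)Oc2cc(OCc3ccc(OC)cc3)cc(O)c21 | intermediate
5 | (2S)-5-hydroxy-6-iodo-7-[(4-methoxybenzyl)oxy]-2-(4-methoxyphenyl)chroman-4-one | O=C1C[C@@H](c2ccc(OC)cc2)Oc2cc(OCc3ccc(OC)cc3)c(I)c(O)c21 | intermediate
6 | (2S)-6-iodo-7-[(4-methoxybenzyl)oxy]-2-(4-methoxyphenyl)-4-oxochroman-5-yl trifluoromethanesulfonate | O=C1C[C@@H](c2ccc(OC)cc2)Oc2cc(OCc3ccc(OC)cc3)c(I)c(OS(=O)(=O)C(F)(F)F)c21 | intermediate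
7 | (2S)-6-iodo-4-methoxy-7-[(4-methoxybenzyl)oxy]-2-(4-methoxyphenyl)-2H-chromen-5-yl trifluoromethanesulfonate (methyl enol ether, not isolated) | COC1=C[C@@H](c2ccc(OC)cc2)Oc2cc(OCc3ccc(OC)cc3)c(I)c(OS(=O)(=O)C(F)(F)F)c21 | intermediate
8 | methyl (2S,3S)-5-iodo-6-[(4-methoxybenzyl)oxy]-2-(4-methoxyphenyl)-4-(triflyloxy)-2,3-dihydrobenzofuran-3-carboxylate (trans) | COC(=O)[C@@H]1[C@@H](c2ccc(OC)cc2)Oc2cc(OCc3ccc(OC)cc3)c(I)c(OS(=O)(=O)C(F)(F)F)c21 | intermediate
9 | 3,5-dimethoxyphenylboronic acid | COc1cc(OC)cc(B(O)O)c1 | starting material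
10 | methyl (2S,3S)-5-(3,5-dimethoxybenzoyl)-6-[(4-methoxybenzyl)oxy]-2-(4-methoxyphenyl)-4-(triflyloxy)-2,3-dihydrobenzofuran-3-carboxylate | COC(=O)[C@@H]1[C@@H](c2ccc(OC)cc2)Oc2cc(OCc3ccc(OC)cc3)c(C(=O)c3cc(OC)cc(OC)c3)c(OS(=O)(=O)C(F)(F)F)c21 | intermediate
11 | N-(tert-butyldimethylsilyl)hydrazone of ketone 10 (not isolated) | COC(=O)[C@@H]1[C@@H](c2ccc(OC)cc2)Oc2cc(OCc3ccc(OC)cc3)c(C(=NN[Si](C)(C)C(C)(C)C)c3cc(OC)cc(OC)c3)c(OS(=O)(=O)C(F)(F)F)c21 | intermediate
12 | hydrazone of ketone 10 | COC(=O)[C@@H]1[C@@H](c2ccc(OC)cc2)Oc2cc(OCc3ccc(OC)cc3)c(C(=NN)c3cc(OC)cc(OC)c3)c(OS(=O)(=O)C(F)(F)F)c21 | intermediate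
13 | methyl (2S,3S)-5-[diazo(3,5-dimethoxyphenyl)methyl]-6-[(4-methoxybenzyl)oxy]-2-(4-methoxyphenyl)-4-(triflyloxy)-2,3-dihydrobenzofuran-3-carboxylate (not isolated) | COC(=O)[C@@H]1[C@@H](c2ccc(OC)cc2)Oc2cc(OCc3ccc(OC)cc3)c(C(=[N+]=[N-])c3cc(OC)cc(OC)c3)c(OS(=O)(=O)C(F)(F)F)c21 | intermediate
14 | methyl (2S,3S,5R,6S)-5-(3,5-dimethoxyphenyl)-2,6-bis(4-methoxyphenyl)-4-(triflyloxy)-2,3,5,6-tetrahydrobenzo[1,2-b:5,4-b']difuran-3-carboxylate (remote ring cis) | FC(F)(F)S(=O)(=O)Oc1c2c(cc3c1[C@@H](c1cc(OC)cc(OC)c1)[C@@H](c1ccc(OC)cc1)O3)O[C@H](c1ccc(OC)cc1)[C@H]2C(=O)OC | intermediate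
15 | methyl (2S,3S,5R,6R)-5-(3,5-dimethoxyphenyl)-2,6-bis(4-methoxyphenyl)-4-(triflyloxy)-2,3,5,6-tetrahydrobenzo[1,2-b:5,4-b']difuran-3-carboxylate (both rings trans) | FC(F)(F)S(=O)(=O)Oc1c2c(cc3c1[C@@H](c1cc(OC)cc(OC)c1)[C@H](c1ccc(OC)cc1)O3)O[C@H](c1ccc(OC)cc1)[C@H]2C(=O)OC | intermediate
16 | methyl (2S,3S,5R,6R)-4-allyl-5-(3,5-dimethoxyphenyl)-2,6-bis(4-methoxyphenyl)-2,3,5,6-tetrahydrobenzo[1,2-b:5,4-b']difuran-3-carboxylate | C=CCc1c2c(cc3c1[C@@H](c1cc(OC)cc(OC)c1)[C@H](c1ccc(OC)cc1)O3)O[C@H](c1ccc(OC)cc1)[C@H]2C(=O)OC | intermediate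
17 | methyl (2S,3S,5R,6R)-5-(3,5-dimethoxyphenyl)-2,6-bis(4-methoxyphenyl)-4-[(2E)-4-oxopent-2-en-1-yl]-2,3,5,6-tetrahydrobenzo[1,2-b:5,4-b']difuran-3-carboxylate | CC(=O)/C=C/Cc1c2c(cc3c1[C@@H](c1cc(OC)cc(OC)c1)[C@H](c1ccc(OC)cc1)O3)O[C@H](c1ccc(OC)cc1)[C@H]2C(=O)OC | intermediate
18 | 4-methoxyphenylboronic acid | COc1ccc(B(O)O)cc1 | starting material
19 | methyl (2S,3S,5R,6R)-5-(3,5-dimethoxyphenyl)-2,6-bis(4-methoxyphenyl)-4-[(2R)-2-(4-methoxyphenyl)-4-oxopentyl]-2,3,5,6-tetrahydrobenzo[1,2-b:5,4-b']difuran-3-carboxylate | COc1ccc([C@@H](CC(C)=O)Cc2c3c(cc4c2[C@@H](c2cc(OC)cc(OC)c2)[C@H](c2ccc(OC)cc2)O4)O[C@H](c2ccc(OC)cc2)[C@H]3C(=O)OC)cc1 | intermediate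
20 | (4R)-5-[(2S,3R,5R,6R)-5-(3,5-dimethoxyphenyl)-3-(hydroxymethyl)-2,6-bis(4-methoxyphenyl)-2,3,5,6-tetrahydrobenzo[1,2-b:5,4-b']difuran-4-yl]-4-(4-methoxyphenyl)pentan-2-ol (carbinol epimers) | COc1ccc([C@@H](CC(C)O)Cc2c3c(cc4c2[C@@H](c2cc(OC)cc(OC)c2)[C@H](c2ccc(OC)cc2)O4)O[C@H](c2ccc(OC)cc2)[C@H]3CO)cc1 | intermediate
21 | (2S,3S,5R,6R)-5-(3,5-dimethoxyphenyl)-2,6-bis(4-methoxyphenyl)-4-[(2R)-2-(4-methoxyphenyl)-4-oxopentyl]-2,3,5,6-tetrahydrobenzo[1,2-b:5,4-b']difuran-3-carbaldehyde (not isolated) | COc1ccc([C@@H](CC(C)=O)Cc2c3c(cc4c2[C@@H](c2cc(OC)cc(OC)c2)[C@H](c2ccc(OC)cc2)O4)O[C@H](c2ccc(OC)cc2)[C@H]3C=O)cc1 | intermediate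
22 | methyl (2E)-3-{(2S,3S,5R,6R)-5-(3,5-dimethoxyphenyl)-2,6-bis(4-methoxyphenyl)-4-[(2R)-2-(4-methoxyphenyl)-4-oxopentyl]-2,3,5,6-tetrahydrobenzo[1,2-b:5,4-b']difuran-3-yl}prop-2-enoate (keto acrylate, key-step precursor) | COc1ccc([C@@H](CC(C)=O)Cc2c3c(cc4c2[C@@H](c2cc(OC)cc(OC)c2)[C@H](c2ccc(OC)cc2)O4)O[C@H](c2ccc(OC)cc2)[C@H]3/C=C/C(=O)OC)cc1 | intermediate
23 | Michael adduct: seven-membered ring closed, acetyl group on the carbon next to Ca and CH2CO2Me arm on the carbon next to Cf (two new centres unassigned; not isolated) | COc1ccc([C@@H]2Cc3c4c(cc5c3[C@@H](c3cc(OC)cc(OC)c3)[C@H](c3ccc(OC)cc3)O5)O[C@H](c3ccc(OC)cc3)[C@H]4C(CC(=O)OC)C2C(C)=O)cc1 | intermediate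
24 | cyclohexane-1,3-dione fused on the seven-membered ring (key-step product; ring-fusion centres unassigned) | COc1ccc([C@@H]2Cc3c4c(cc5c3[C@@H](c3cc(OC)cc(OC)c3)[C@H](c3ccc(OC)cc3)O5)O[C@H](c3ccc(OC)cc3)[C@H]4C3CC(=O)CC(=O)C32)cc1 | intermediate
25 | ring B monomethyl ether (free OH on the ring B carbon next to the Ca-bearing carbon; not isolated) | COc1ccc([C@@H]2Cc3c4c(cc5c3[C@@H](c3cc(OC)cc(OC)c3)[C@H](c3ccc(OC)cc3)O5)O[C@H](c3ccc(OC)cc3)[C@H]4c3cc(OC)cc(O)c32)cc1 | intermediate
26 | nonamethyl ether of the target | COc1ccc([C@@H]2Cc3c4c(cc5c3[C@@H](c3cc(OC)cc(OC)c3)[C@H](c3ccc(OC)cc3)O5)O[C@H](c3ccc(OC)cc3)[C@H]4c3cc(OC)cc(OC)c32)cc1 | intermediate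
27 | CNP0136963.1 (Ca S, Cc R, Cd R, Ce S, Cf S) | Oc1ccc([C@@H]2Cc3c4c(cc5c3[C@@H](c3cc(O)cc(O)c3)[C@H](c3ccc(O)cc3)O5)O[C@H](c3ccc(O)cc3)[C@H]4c3cc(O)cc(O)c32)cc1 | target

## Step count and risks

Total step count: 17. Longest linear sequence: 17 steps, from naringenin 1 to target 27.

**Step 15 (key step).** The most likely failure is that proton transfer at Cf outruns C–C bond formation. The hydrogen on Cf is benzylic and γ to the ester, so methoxide can form the dienolate, which leads to deconjugation of the acrylate, to epimerisation at Cf before the ring closes, or simply to a stalled seven-membered closure while methoxide adds reversibly to the acrylate. The fallback removes base from the Michael step. It sets out from 22, which is converted with Me3SiCl, NaI and Et3N in MeCN into the more substituted trimethylsilyl enol ether F1. F1 is closed by an intramolecular Mukaiyama–Michael reaction (catalytic Me3SiOTf, CH2Cl2, −78 °C, aqueous work-up) to keto ester 23, now isolated. In 23 the hydrogen on Cf is no longer activated, so a separate Claisen closure with KOtBu in THF can be used, and the route is rejoined at 24.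

**Step 5.** The acid needed for the ring contraction may cleave the 4-methoxybenzyl ether, after which the freed phenol would be oxidised. A 2,3-shift of the electron-rich C2 aryl group (isoflavone formation) or dehydrogenation to the flavone may also compete with the shift of the triflate-bearing ring A carbon. The fallback reaches the same ester under non-acidic conditions by a Wolff rearrangement. It sets out from 6, which is acylated at C3 (LiN(SiMe3)2, CF3CO2CH2CF3, THF, −78 °C) to the trifluoroacetyl ketone F2. Diazo transfer with loss of the trifluoroacetyl group (MsN3, Et3N, MeCN) gives the 3-diazo flavanone F3. Its Wolff rearrangement in methanol (silver benzoate, AgO2CPh, with Et3N, or 365 nm light) contracts the ring to the methyl ester, formed partly as the cis ester F4. NaOMe in MeOH converts F4 into the trans ester, so the route is rejoined at 8.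

**Step 8.** The carbene carbon sits on an aryl ring with two ortho substituents, which twists it out of conjugation. Facial control by the catalyst may therefore be poor, and azine formation may compete with insertion. At the hydrazone stage just before, the neighbouring triflate may also transfer its sulfonyl group to nitrogen. The fallback avoids hydrazone and carbene altogether and accepts a separation of diastereomers, which is possible because Ce and Cf are already fixed. It sets out from 10, which NaBH4 in MeOH–THF reduces to the benzhydrol F5. 4-Toluenesulfinic acid with CF3CO2H in CH2Cl2 removes the 4-methoxybenzyl group and replaces the benzhydrylic hydroxyl, giving the phenol sulfone F6. Cs2CO3 in MeCN eliminates sulfinate to the ortho-quinone methide F7, which is intercepted by the ylide of (4-methoxybenzyl)dimethylsulfonium tetrafluoroborate in a [4+1] annulation. This gives the trans ring as 15 together with its (5S,6S) diastereomer F8, which is removed by chromatography, and the route is rejoined at 15.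

**Step 16.** Iodine may substitute the one free position of ring C, which lies between two ether oxygens, and the hydrogen iodide released in hot methanol may open a benzylic aryl ether by solvolysis. The fallback replaces halogenation–elimination by a palladium-catalysed aerobic dehydrogenation. It sets out from 24, which with Pd(O2CCF3)2 (divalent palladium), 2-(dimethylamino)pyridine, TsOH and O2 in DMSO at 80 °C should give the free resorcinol F9. F9 needs no methylation and goes directly into the BBr3 step, so the route is rejoined at 27.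

## Further compounds

F1 | step 15 | trimethylsilyl enol ether of 22 at the internal (CH=C(OSiMe3)CH3) position | COc1ccc([C@@H](C=C(C)O[Si](C)(C)C)Cc2c3c(cc4c2[C@@H](c2cc(OC)cc(OC)c2)[C@H](c2ccc(OC)cc2)O4)O[C@H](c2ccc(OC)cc2)[C@H]3/C=C/C(=O)OC)cc1
F2 | step 5 | 3-(trifluoroacetyl) derivative of flavanone 6 (C2 geometry unchanged, C3 unassigned) | O=C1C(C(=O)C(F)(F)F)[C@@H](c2ccc(OC)cc2)Oc2cc(OCc3ccc(OC)cc3)c(I)c(OS(=O)(=O)C(F)(F)F)c21
F3 | step 5 | 3-diazo derivative of flavanone 6 (C2 geometry unchanged) | O=C1C(=[N+]=[N-])[C@@H](c2ccc(OC)cc2)Oc2cc(OCc3ccc(OC)cc3)c(I)c(OS(=O)(=O)C(F)(F)F)c21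
F4 | step 5 | methyl (2S,3R)-5-iodo-6-[(4-methoxybenzyl)oxy]-2-(4-methoxyphenyl)-4-(triflyloxy)-2,3-dihydrobenzofuran-3-carboxylate (cis ester) | COC(=O)[C@H]1[C@@H](c2ccc(OC)cc2)Oc2cc(OCc3ccc(OC)cc3)c(I)c(OS(=O)(=O)C(F)(F)F)c21
F5 | step 8 | benzhydrol from ketone 10 (carbinol epimers) | COC(=O)[C@@H]1[C@@H](c2ccc(OC)cc2)Oc2cc(OCc3ccc(OC)cc3)c(C(O)c3cc(OC)cc(OC)c3)c(OS(=O)(=O)C(F)(F)F)c21
F6 | step 8 | methyl (2S,3S)-5-[(3,5-dimethoxyphenyl)(4-tolylsulfonyl)methyl]-6-hydroxy-2-(4-methoxyphenyl)-4-(triflyloxy)-2,3-dihydrobenzofuran-3-carboxylate (sulfone epimers) | COC(=O)[C@@H]1[C@@H](c2ccc(OC)cc2)Oc2cc(O)c(C(c3cc(OC)cc(OC)c3)S(=O)(=O)c3ccc(C)cc3)c(OS(=O)(=O)C(F)(F)F)c21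
F7 | step 8 | ortho-quinone methide from F6 (exocyclic 3,5-dimethoxybenzylidene next to the ring carbonyl) | COC(=O)[C@@H]1[C@@H](c2ccc(OC)cc2)OC2=CC(=O)C(=Cc3cc(OC)cc(OC)c3)C(OS(=O)(=O)C(F)(F)F)=C12
F8 | step 8 | methyl (2S,3S,5S,6S)-5-(3,5-dimethoxyphenyl)-2,6-bis(4-methoxyphenyl)-4-(triflyloxy)-2,3,5,6-tetrahydrobenzo[1,2-b:5,4-b']difuran-3-carboxylate (diastereomer of 15) | FC(F)(F)S(=O)(=O)Oc1c2c(cc3c1[C@H](c1cc(OC)cc(OC)c1)[C@@H](c1ccc(OC)cc1)O3)O[C@H](c1ccc(OC)cc1)[C@H]2C(=O)OC
F9 | step 16 | heptamethyl ether of the target with free resorcinol ring B | COc1ccc([C@@H]2Cc3c4c(cc5c3[C@@H](c3cc(OC)cc(OC)c3)[C@H](c3ccc(OC)cc3)O5)O[C@H](c3ccc(OC)cc3)[C@H]4c3cc(O)cc(O)c32)cc1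
A1 | alternative 1 | methyl (2R,3R)-6-(benzyloxy)-2-(4-methoxyphenyl)-4-(triflyloxy)-2,3-dihydrobenzofuran-3-carboxylate | COC(=O)[C@H]1[C@H](c2ccc(OC)cc2)Oc2cc(OCc3ccccc3)cc(OS(=O)(=O)C(F)(F)F)c21
A2 | alternative 1 | (2R)-7-(benzyloxy)-2-(4-methoxyphenyl)-4-oxochroman-5-yl trifluoromethanesulfonate | O=C1C[C@H](c2ccc(OC)cc2)Oc2cc(OCc3ccccc3)cc(OS(=O)(=O)C(F)(F)F)c21
A3 | alternative 1 | (2R)-naringenin | O=C1C[C@H](c2ccc(O)cc2)Oc2cc(O)cc(O)c21
A4 | alternative 2 | (2R,3R)-4-{[(tert-butyldimethylsilyl)oxy]methyl}-3-(3,5-dimethoxyphenyl)-2-(4-methoxyphenyl)-2,3-dihydrobenzofuran-6-ol | CC(C)(C)[Si](C)(C)OCc1cc(O)cc2c1[C@@H](c1cc(OC)cc(OC)c1)[C@H](c1ccc(OC)cc1)O2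
A5 | alternative 2 | 2-{[(tert-butyldimethylsilyl)oxy]methyl}-4-diazo-5-(3,5-dimethoxyphenyl)-6-(ethynyloxy)-6-(4-methoxyphenyl)hex-1-en-3-one (C5 and C6 as in A4) | C#CO[C@@H](c1ccc(OC)cc1)[C@H](c1cc(OC)cc(OC)c1)C(=[N+]=[N-])C(=O)C(=C)CO[Si](C)(C)C(C)(C)C
A6 | alternative 3 | dibenzosuberene with the Ca=Cb double bond (nonamethyl ether) | COc1ccc(C2=Cc3c4c(cc5c3[C@@H](c3cc(OC)cc(OC)c3)[C@H](c3ccc(OC)cc3)O5)O[C@H](c3ccc(OC)cc3)[C@H]4c3cc(OC)cc(OC)c32)cc1
A7 | alternative 3 | eight-membered sulfone with SO2 between Ca and Cb (Ca unassigned) | COc1ccc(C2S(=O)(=O)Cc3c4c(cc5c3[C@@H](c3cc(OC)cc(OC)c3)[C@H](c3ccc(OC)cc3)O5)O[C@H](c3ccc(OC)cc3)[C@H]4c3cc(OC)cc(OC)c32)cc1
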